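A direct plan would keep ring A as a ready-made benzene ring. 2,4-Dihydroxy-3,5-dimethoxyacetophenone A1, reached from a simpler resorcinol ketone by bromination and copper-mediated bromide-to-methoxide exchange, would be condensed with isovanillin A2 to chalcone A3. A3 would be cyclised oxidatively to the 5-deoxyflavone A4, and the C5 hydroxyl would be introduced last by carbonyl-directed C–H oxygenation after masking of the phenols.
Its weakest steps would be:
- the late C5–H oxygenation, because a strong oxidant would meet a tetra-oxygenated ring that is prone to quinone formation, and site control on such a flavone is untested;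
- the bromide-to-methoxide exchange, because hot methoxide on a free bis-phenolic methyl ketone invites reduction and aldol side paths;
- the masking and unmasking of the phenols, which would add two steps and no complexity.

The route rests on building ring A last, from open-chain pieces, on a preformed ring C. Ring A reads as a folded poly-β-carbonyl chain: C5 and C7 are acyl carbons, C6 and C8 are methoxy-bearing methylene carbons. Pyranone ester 8, a masked 1,3,5-tricarbonyl compound, already holds C4a, C8a, the C8 methoxymethyl group and the C5 carboxyl. In one operation its lateral carbanion is acylated by methyl methoxyacetate (C7–C8) and the new ketone closes onto the ring ester (C5–C6); enolisation then gives the hexasubstituted benzene with every oxygen in place. No arene C–H oxidation, no halide-to-methoxide exchange and no phenol masking for an oxidant is needed.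

Key step: step 4

Remark: tricarbonyl compounds 7 and 10 are drawn as keto forms but exist and react as enols or enolates, so the sp3 centre drawn in each has no stereochemical consequence; the target has no stereocentre.

Step 1
Reactants: 1 3-(benzyloxy)-4-methoxybenzaldehyde
Product: 2 2-(benzyloxy)-4-(2,2-dibromoethenyl)-1-methoxybenzene
Conditions: CBr4 (2 equiv), PPh3 (4 equiv), CH2Cl2, 0 °C
Reagents that add atoms: carbon tetrabromide, BrC(Br)(Br)Br
Why: First half of the Corey–Fuchs sequence, in which the dibromomethylene ylide formed from PPh3 and CBr4 olefinates the aldehyde in a Wittig reaction while the benzyl and methyl ethers are inert.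

Step 2
Reactants: 2 2-(benzyloxy)-4-(2,2-dibromoethenyl)-1-methoxybenzene
Product: 4 3-[3-(benzyloxy)-4-methoxyphenyl]prop-2-ynoic acid, via lithium acetylide 3 (not isolated)
Conditions: n-BuLi (2.2 equiv), THF, −78 °C; then CO2 (g), −78 °C to rt; then 1 M HCl, 0 °C
Reagents that add atoms: carbon dioxide, O=C=O
Why: Second half of the Corey–Fuchs sequence, in which bromine–lithium exchange and α-elimination give the alkyne by a Fritsch–Buttenberg–Wiechell 1,2-shift, the second equivalent of n-BuLi gives acetylide 3, and carboxylation gives the propiolic acid, the benzylic ether not being metalated in the cold.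

Step 3
Reactants: 4 3-[3-(benzyloxy)-4-methoxyphenyl]prop-2-ynoic acid; 5 methyl 4-methoxy-3-oxobutanoate (methyl 4-methoxyacetoacetate)
Product: 8 methyl 6-[3-(benzyloxy)-4-methoxyphenyl]-2-(methoxymethyl)-4-oxo-4H-pyran-3-carboxylate, via acid chloride 6 (not isolated), via ynone triketo ester 7 (not isolated)
Conditions: (COCl)2 (1.2 equiv), DMF (cat.), CH2Cl2, 0 °C to rt, evaporate; then 5 (1.1 equiv), MgCl2 (1.1 equiv), pyridine (2.2 equiv), CH2Cl2, 0 °C to rt; then TsOH·H2O (10 mol %), toluene, 60 °C
Reagents that add atoms: none
Why: C-acylation of the magnesium chelate of a β-keto ester by an acid chloride, followed by acid-catalysed 6-endo-dig oxa-Michael addition of the methoxyacetyl enol oxygen to the ynone β-carbon, is the long-known route from alkynoyl chlorides and acetoacetates to 4-pyranone-3-carboxylates, and the electron-rich aryl group stabilises positive charge at the β-carbon and so favours the six- over the five-membered closure.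

Step 4
Reactants: 8 methyl 6-[3-(benzyloxy)-4-methoxyphenyl]-2-(methoxymethyl)-4-oxo-4H-pyran-3-carboxylate; 9 methyl methoxyacetate
Product: 11 2-[3-(benzyloxy)-4-methoxyphenyl]-5,7-dihydroxy-6,8-dimethoxy-4H-chromen-4-one (acerosin 3'-O-benzyl ether), via lateral ketone 10 (not isolated)
Conditions: LiN(SiMe3)2 (1.1 equiv), THF, −78 °C; 9 (1.2 equiv), −78 to 0 °C; then LiN(i-Pr)2 (2.5 equiv), −78 °C to rt; then 1 M HCl
Reagents that add atoms: none
Why: Proposed new method: LiN(SiMe3)2 removes a proton from the C2 methoxymethyl group of 8 (γ to both the ring ketone and the ester), the dienolate is acylated at this exocyclic carbon by ester 9 in a Claisen condensation (C7–C8) that the released methoxide drives by deprotonating ketone 10, and LiN(i-Pr)2 then forms the α′-carbanion at the terminal CH2OMe of 10, which adds to the neighbouring ring ester in a Dieckmann-type closure (C5–C6); loss of methoxide and double enolisation give the benzene ring. The closest known reaction types are the lateral acylation of 2-alkyl-4-pyranone anions by esters and the base-mediated closure of 2-(2-oxoalkyl)benzoates to naphthalene-1,3-diols, which have not been combined on a 4-pyranone-3-carboxylate. Ring A closes in the 6-exo-trig mode, and no stereocentre results because the CH(OMe) carbon of 10 ends as aromatic C8. The step needs exocyclic C-acylation in the first stage, which restores the pyranone and leads to the only product that can be trapped as a stabilised enolate, and C- instead of O-acylation in the second, where an enol lactone would be reopened by methoxide while the aromatic bis-phenoxide of 11 is the thermodynamic sink. The substrate secures the rest: the ester on C3 of 8 has no α-hydrogen and cannot be switched off by enolisation, the C8a carbonyl is locked in the pyranone and cannot lactonise, and the ring carries negative charge throughout, which shields C2 and C6 from methoxide.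

Step 5
Reactants: 11 2-[3-(benzyloxy)-4-methoxyphenyl]-5,7-dihydroxy-6,8-dimethoxy-4H-chromen-4-one
Product: 12 acerosin [5,7-dihydroxy-2-(3-hydroxy-4-methoxyphenyl)-6,8-dimethoxy-4H-chromen-4-one]
Conditions: H2 (1 atm), Pd/C (10 wt % Pd), EtOAc/MeOH, rt
Reagents that add atoms: none
Why: Hydrogenolysis of a benzyl aryl ether over palladium on carbon should free the ring B phenol, since the C2–C3 double bond of a flavone is part of a vinylogous ester that resists hydrogenation at one atmosphere and room temperature and the methyl ethers are untouched.

**Compound list**
1 | 3-(benzyloxy)-4-methoxybenzaldehyde | COc1ccc(C=O)cc1OCc1ccccc1 | starting material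
2 | 2-(benzyloxy)-4-(2,2-dibromoethenyl)-1-methoxybenzene | COc1ccc(C=C(Br)Br)cc1OCc1ccccc1 | intermediate
3 | lithium [3-(benzyloxy)-4-methoxyphenyl]acetylide (formed in the flask) | [Li]C#Cc1ccc(OC)c(OCc2ccccc2)c1 | intermediate
4 | 3-[3-(benzyloxy)-4-methoxyphenyl]prop-2-ynoic acid | COc1ccc(C#CC(=O)O)cc1OCc1ccccc1 | intermediate
5 | methyl 4-methoxy-3-oxobutanoate | COCC(=O)CC(=O)OC | starting material
6 | 3-[3-(benzyloxy)-4-methoxyphenyl]prop-2-ynoyl chloride (formed in the flask) | COc1ccc(C#CC(=O)Cl)cc1OCc1ccccc1 | intermediate
7 | methyl 5-[3-(benzyloxy)-4-methoxyphenyl]-2-(methoxyacetyl)-3-oxopent-4-ynoate (formed in the flask, enolised) | COCC(=O)C(C(=O)OC)C(=O)C#Cc1ccc(OC)c(OCc2ccccc2)c1 | intermediate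
8 | methyl 6-[3-(benzyloxy)-4-methoxyphenyl]-2-(methoxymethyl)-4-oxo-4H-pyran-3-carboxylate | COCc1oc(-c2ccc(OC)c(OCc3ccccc3)c2)cc(=O)c1C(=O)OC | intermediate
9 | methyl methoxyacetate | COCC(=O)OC | starting material
10 | methyl 6-[3-(benzyloxy)-4-methoxyphenyl]-2-(1,3-dimethoxy-2-oxopropyl)-4-oxo-4H-pyran-3-carboxylate (formed in the flask as its enolate, racemic) | COCC(=O)C(OC)c1oc(-c2ccc(OC)c(OCc3ccccc3)c2)cc(=O)c1C(=O)OC | intermediate
11 | 2-[3-(benzyloxy)-4-methoxyphenyl]-5,7-dihydroxy-6,8-dimethoxy-4H-chromen-4-one | COc1ccc(-c2cc(=O)c3c(O)c(OC)c(O)c(OC)c3o2)cc1OCc1ccccc1 | intermediate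
12 | acerosin | COc1ccc(-c2cc(=O)c3c(O)c(OC)c(O)c(OC)c3o2)cc1O | target

Total step count: 5. Longest linear sequence: 5 steps (1 → 2 → 4 → 8 → 11 → 12; compounds 5 and 9 are purchased).

Steps most likely to fail:

Step 4. Ester 9 may be enolised instead of attacked, or the second closure may stall at ketone 10 or end in O-acylation. The fallback sets out from 8 and returns at 11, with the two bond formations separated and each run as a known reaction. The lateral lithium dienolate of 8 (LiN(SiMe3)2, THF, −78 °C) would be acylated with N,2-dimethoxy-N-methylacetamide. Its tetrahedral adduct survives until work-up, so neither alkoxide nor a second enolate is present, and ketone 10 would be isolated. Ketone 10 would then be closed in a separate intramolecular Claisen condensation under equilibrating conditions (Mg(OMe)2 or NaOMe, MeOH, reflux), in which an enol lactone from O-acylation is reopened and the aromatic bis-phenoxide of 11 accumulates. No compound outside the list is made (F0).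

Step 3. The ynoyl chloride may take up chloride or pyridine at its β-carbon, or acylate the enolate on oxygen. The fallback sets out from 4 and returns at 8, with the order of the two acylations inverted. Acid 4 would be activated with 1,1'-carbonyldiimidazole to 1-{3-[3-(benzyloxy)-4-methoxyphenyl]prop-2-ynoyl}-1H-imidazole F1. F1 would acylate the lithium enolate of methyl acetate (THF, −78 °C) to give methyl 5-[3-(benzyloxy)-4-methoxyphenyl]-3-oxopent-4-ynoate F2. The magnesium chelate of F2 (MgCl2, pyridine, CH2Cl2) would then be C-acylated with methoxyacetyl chloride, a saturated acid chloride with no conjugate acceptor site, to the same triketo ester 7, which would close to 8 with TsOH as in the route.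

Step 5. Partial saturation of the C2–C3 double bond or slow turnover on a chelating polyphenol may occur. The fallback sets out from 11 and ends at 12: Lewis-acid debenzylation with BCl3 and pentamethylbenzene as cation scavenger (CH2Cl2, −78 °C). This cleaves the benzyl ether by ionisation, leaves the enone untouched, and is cold and brief enough to spare the methyl ethers. No new compound is made (F0).

**Further compounds**
F0 | step 4 | none | none
F1 | step 3 | 1-{3-[3-(benzyloxy)-4-methoxyphenyl]prop-2-ynoyl}-1H-imidazole | COc1ccc(C#CC(=O)n2ccnc2)cc1OCc1ccccc1
F2 | step 3 | methyl 5-[3-(benzyloxy)-4-methoxyphenyl]-3-oxopent-4-ynoate | COC(=O)CC(=O)C#Cc1ccc(OC)c(OCc2ccccc2)c1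
F0 | step 5 | none | none
A1 | direct plan | 2,4-dihydroxy-3,5-dimethoxyacetophenone | CC(=O)c1cc(OC)c(O)c(OC)c1O
A2 | direct plan | isovanillin (3-hydroxy-4-methoxybenzaldehyde) | COc1ccc(C=O)cc1O
A3 | direct plan | (E)-1-(2,4-dihydroxy-3,5-dimethoxyphenyl)-3-(3-hydroxy-4-methoxyphenyl)prop-2-en-1-one | COc1ccc(/C=C/C(=O)c2cc(OC)c(O)c(OC)c2O)cc1O
A4 | direct plan | 7-hydroxy-2-(3-hydroxy-4-methoxyphenyl)-6,8-dimethoxy-4H-chromen-4-one | COc1ccc(-c2cc(=O)c3cc(OC)c(O)c(OC)c3o2)cc1O
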